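The readings come from a simulation for substances that don't exist; scatter was added.

**Time of reading.** At 20 min you read ash, oak and cedar, which differ in their reagent charge. How much target stands in each?

common to all: starting material 0.40 M
- east: reagent 0.85 M; run made earlier
- west: reagent 1.4 M; run made earlier
- ash: reagent 0.600 M; time 20 min
- oak: reagent 0.780 M; time 20 min
- cedar: reagent 1.00 M; time 20 min

| run | time / min | target / % | starting material / % |
|---|---|---|---|
| east | 2.00 | 35.5 | 46.1 |
| east | 4.00 | 47.4 | 25.1 |
| east | 6.00 | 54.5 | 13.1 |
| east | 8.00 | 59.5 | 8.3 |
| east | 10.0 | 60.0 | 5.5 |
| west | 0.833 | 27.4 | 55.8 |
| west | 2.50 | 51.7 | 21.4 |
| west | 5.00 | 60.7 | 5.3 |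
| west | 8.00 | 62.9 | 0.8 |
| west | 10.0 | 64.0 | 0 |

(standard deviation of a reading: 1 percentage point)

- which of the two there is more of at the end, ash (target / side product)
- which of the two there is more of at the end, oak (target / side product)
- which of the two there is more of at the end, cedar (target / side product)
- final target, as a percentage of the starting material charged, in ash
- final target, as a percentage of the starting material charged, in oak
- final target, as a percentage of the starting material charged, in cedar



**Target share.** Assume one reagent is used per starting material. West at its first reading holds about 1.22 M reagent, and target per starting material consumed is 62.0%. East at 10.0 min holds about 0.472 M and gives 63.5%. The gap is 1.5 percentage points, but the west ratio divides by 44.2% consumed, so a scatter of 1 point in its target reading becomes about twice that in the ratio; so freeze the ratio. Target formed per starting material consumed, the target share or selectivity, reads 63.7% from the last readings of both runs.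

**Rate constant.** Let the rate be k times starting material times reagent. The ratio of reagent to starting material then grows by the exponential of k times excess reagent times time. East at 4.00 min gives k = 0.527 /M/min, and west at 2.50 min gives 0.515 /M/min. I take 0.521 /M/min.

**First number.** With reagent frozen at its charge, ash keeps 0.193% starting material, so nearly the full share appears as target.

**Weak link.** One reagent per starting material takes ash's reagent toward about 0.200 M, a third of its charge, so that freeze fails. Using the growing ratio instead, I get starting material left at 4.53% in ash, 0.940% in oak and 0.116% in cedar. Share times consumed gives me 60.8%, 63.1% and 63.6% target. The remainder of what is consumed, 36.3%, is less than the share, so target leads.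

**The forecast.** It names target, target and target as the larger product, with 61%, 63% and 64%, noting: “Target per starting material consumed is about 64% at every point”.

**The flasks.** Target reaches 60.9% in ash, 63.2% in oak and 63.7% in cedar, above side product at 27.4%, 27.9% and 27.1%.

    reagent + intermediate A ⇌ intermediate B (K = 0.970 /M, k = 0.00260 /M/s)
    intermediate B ⇌ intermediate C (K = 1.30, k = 9.80 × 10⁻⁴ /s)
    starting material + reagent → target (k = 0.00580 /M/s)
    starting material + reagent → intermediate A (k = 0.00330 /M/s)
    intermediate A → side product (k = 0.00240 /s)

Target and intermediate A arise side by side, at 1.8 to one at the start in ash. A neighbouring flask, like ash but with 1.6 M starting material, has 0.375 equiv reagent, which makes reagent the limiting reagent. The share times the starting material that reagent can consume gives 23.9% target. That flask gives 23.8%, with 63% of its starting material and 0.041% of its reagent left.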